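**Plan**

1. Numbering: lactone O1, C2 (carbonyl), C3 (carries the 4-hydroxy-3,5-dimethoxybenzyl group), C4 (carries the 3,4-dimethoxybenzyl group through C7), C5; the veratryl ring is C1'–C6', with C1' on C7 and methoxy groups on C3' and C4'.
2. Retrosynthetic cuts, in order: the C7 methylene and the phenol go back to a C7 ketone and a benzyl ether; the veratryl ring is cut at C1'–C2' and C5'–C6', leaving an ethynyl ketone at C7 and 2,3-dimethoxybutadiene; the C7–alkyne bond goes back to a C4 carboxyl group; the C3–CH2Ar bond is cut to (R)-paraconic acid and a benzylic bromide from syringaldehyde.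
3. Enabling feature: C3' and C4' carry adjacent methoxy groups and are flanked by the unsubstituted C2' and C5', which is the carbon pattern of 2,3-dimethoxybutadiene; C1' and C6' with C7 attached are what a terminal alkyne activated by a C7 carbonyl supplies.
4. Forward order: the lactone ring first (hydroxymethylation of a succinate imide, lactonization), then the C3 benzyl group, then the C7 ynone, then the veratryl ring as the last ring ([4+2] cycloaddition and DDQ), then one hydrogenolysis that removes the C7 oxygen and the benzyl ether.
5. Stereochemistry: C4 comes from the (S)-4-benzyloxazolidinone auxiliary in the hydroxymethylation; C3 comes from alkylation of the carboxylate–enolate dianion anti to the C4 carboxylate (trans); the later steps are neutral or acidic and should not enolize either centre.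

Key step: step 10

**Route**

Step 1
Reactants: 1 (S)-4-benzyloxazolidin-2-one; 2 methyl 4-chloro-4-oxobutanoate
Product: 3 methyl (S)-4-(4-benzyl-2-oxooxazolidin-3-yl)-4-oxobutanoate
Conditions: n-BuLi, THF, −78 °C; then 2, −78 → 0 °C
Reagents that add atoms: none
Why: N-acylation of the lithiated oxazolidinone is the standard loading of an Evans auxiliary, and the acid chloride should react far faster than the methyl ester, so only the imide forms.

Step 2
Reactants: 3 methyl (S)-4-(4-benzyl-2-oxooxazolidin-3-yl)-4-oxobutanoate; 4 1,3,5-trioxane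
Product: 6 (S)-4-benzyl-3-[(R)-5-oxotetrahydrofuran-3-carbonyl]oxazolidin-2-one, via hydroxymethyl imide ester 5 (not isolated)
Conditions: TiCl4, i-Pr2NEt, CH2Cl2, 0 °C; then 4, TiCl4, 0 °C; aq. NH4Cl; crude 5, p-TsOH (cat.), CH2Cl2, rt
Reagents that add atoms: none
Why: Soft enolization gives the chelated (Z)-titanium enolate of the imide only, the auxiliary benzyl group shields one face so that formaldehyde released from trioxane adds to the other (Evans hydroxymethylation, an aldol-type addition) and sets the (R) centre, and the γ-hydroxy ester then closes to the five-membered lactone under acid catalysis.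

Step 3
Reactants: 6 (S)-4-benzyl-3-[(R)-5-oxotetrahydrofuran-3-carbonyl]oxazolidin-2-one
Product: 7 (R)-5-oxotetrahydrofuran-3-carboxylic acid ((R)-paraconic acid)
Conditions: LiOH, H2O2, THF/H2O, 0 °C; Na2SO3; HCl to pH 1, continuous extraction with EtOAc
Reagents that add atoms: hydrogen peroxide, OO
Why: Lithium hydroperoxide should attack the exocyclic imide carbonyl selectively (Evans auxiliary cleavage) without enolizing the stereocentre, and any lactone opened on the way should reclose on acidification.

Step 4
Reactants: 8 syringaldehyde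
Product: 9 4-benzyloxy-3,5-dimethoxybenzaldehyde
Conditions: BnBr, K2CO3, DMF, 60 °C
Reagents that add atoms: benzyl bromide, BrCc1ccccc1
Why: Williamson ether synthesis on the acidic, para-formyl phenol should proceed cleanly and installs a protecting group that the last step removes together with the C7 oxygen.

Step 5
Reactants: 9 4-benzyloxy-3,5-dimethoxybenzaldehyde
Product: 10 (4-benzyloxy-3,5-dimethoxyphenyl)methanol
Conditions: NaBH4, MeOH, 0 °C
Reagents that add atoms: none
Why: Borohydride reduction of an aromatic aldehyde to the benzylic alcohol leaves the ethers untouched.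

Step 6
Reactants: 10 (4-benzyloxy-3,5-dimethoxyphenyl)methanol
Product: 11 2-benzyloxy-5-(bromomethyl)-1,3-dimethoxybenzene
Conditions: PBr3, Et2O, 0 °C; used without storage
Reagents that add atoms: phosphorus tribromide, BrP(Br)Br
Why: Bromination of the benzylic alcohol through its phosphite ester (substitution with PBr3) is standard for electron-rich benzyl alcohols and should give a highly reactive alkylating agent.

Step 7
Reactants: 7 (R)-5-oxotetrahydrofuran-3-carboxylic acid; 11 2-benzyloxy-5-(bromomethyl)-1,3-dimethoxybenzene
Product: 12 (3R,4R)-4-(4-benzyloxy-3,5-dimethoxybenzyl)-5-oxotetrahydrofuran-3-carboxylic acid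
Conditions: NaN(SiMe3)2 (2.2 equiv), THF, −78 °C; then 11, −78 → −30 °C; 1 M HCl
Reagents that add atoms: none
Why: Two equivalents of base should give the carboxylate–lactone enolate dianion (the carboxylate blocks enolization at its own α-carbon and hence the β-elimination that would open the lactone), and the enolate is C-alkylated by the benzylic bromide on the face anti to the neighbouring carboxylate, setting the new centre trans (dianion alkylation of a paraconic acid).

Step 8
Reactants: 12 (3R,4R)-4-(4-benzyloxy-3,5-dimethoxybenzyl)-5-oxotetrahydrofuran-3-carboxylic acid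
Product: 13 (3R,4R)-4-(4-benzyloxy-3,5-dimethoxybenzyl)-N-methoxy-N-methyl-5-oxotetrahydrofuran-3-carboxamide
Conditions: MeNH(OMe)·HCl, EDC·HCl, HOBt, N-methylmorpholine, CH2Cl2, 0 °C → rt
Reagents that add atoms: N,O-dimethylhydroxylamine hydrochloride, CNOC.Cl
Why: Carbodiimide amide coupling under weakly basic conditions should form the Weinreb amide without opening the lactone, and the trans arrangement is also the thermodynamically preferred one.

Step 9
Reactants: 13 (3R,4R)-4-(4-benzyloxy-3,5-dimethoxybenzyl)-N-methoxy-N-methyl-5-oxotetrahydrofuran-3-carboxamide; 14 ethynylmagnesium bromide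
Product: 15 (3R,4R)-3-(4-benzyloxy-3,5-dimethoxybenzyl)-4-propioloyldihydrofuran-2(3H)-one
Conditions: 14 (0.5 M in THF, 2 equiv), THF, −20 → 0 °C; inverse quench into cold 1 M HCl
Reagents that add atoms: none
Why: In this Weinreb ketone synthesis the alkynyl Grignard reagent should add once to the chelating amide, which is more reactive than the lactone at low temperature, and the magnesium chelate holds the adduct until the acidic inverse quench, so the ynone never meets base and the liberated amine is protonated before it can add to the triple bond.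

Step 10
Reactants: 15 (3R,4R)-3-(4-benzyloxy-3,5-dimethoxybenzyl)-4-propioloyldihydrofuran-2(3H)-one; 16 2,3-dimethoxybuta-1,3-diene
Product: 18 (3R,4R)-3-(4-benzyloxy-3,5-dimethoxybenzyl)-4-(3,4-dimethoxybenzoyl)dihydrofuran-2(3H)-one, via cyclohexa-1,4-diene cycloadduct 17 (not isolated)
Conditions: 16 (4 equiv), BHT (cat.), PhMe, 90 °C, sealed tube; evaporation of excess 16; then DDQ (1.05 equiv), PhMe, rt
Reagents that add atoms: none
Why: The ynone of 15, its LUMO lowered by the C7 carbonyl, and the electron-rich diene 16 should combine in a concerted, normal-demand thermal [4+2] cycloaddition that forms the C1'–C2' and C5'–C6' bonds and gives the 1,4-cyclohexadiene 17, after which DDQ abstracts hydride from a doubly allylic CH2 and loss of a proton aromatizes the ring. The closest known reaction type is the Diels–Alder reaction of alkynyl ketones or acetylenic esters with 2,3-dialkoxybutadienes followed by quinone dehydrogenation. The one ring that closes, the veratryl carbocycle, arises by intermolecular cycloaddition (four carbons from the diene, two from the alkyne, two ring bonds in one event) and not by cyclization of a chain. No stereocentre is created; C3 and C4 of the lactone are carried through, and they should survive because the medium is neutral and aprotic, so the C4–H next to the ketone is not enolized and the lactone oxygen is not expelled by β-elimination. No regiochemical question arises because 16 is C2-symmetric, which places the methoxy groups at C3' and C4' by necessity, and the ynone is the only electron-poor π-bond in 15. The oxidation must choose the diene C–H bonds over the syringyl benzylic CH2 and the aryl benzyl ether, which is secured by the driving force of aromatization, by one equivalent of DDQ at room temperature, and by removing excess 16 first so that it does not consume the quinone.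

Step 11
Reactants: 18 (3R,4R)-3-(4-benzyloxy-3,5-dimethoxybenzyl)-4-(3,4-dimethoxybenzoyl)dihydrofuran-2(3H)-one
Product: 19 (3R,4R)-4-(3,4-dimethoxybenzyl)-3-(4-hydroxy-3,5-dimethoxybenzyl)dihydrofuran-2(3H)-one
Conditions: H2 (3 atm), 10% Pd/C, AcOH, HClO4 (cat.), rt
Reagents that add atoms: none
Why: Catalytic hydrogenation in acid should reduce the electron-rich aryl ketone to the benzylic alcohol and hydrogenolyse its C–O bond to the C7 methylene, the same conditions cleave the aryl benzyl ether (benzylic hydrogenolysis), and neither ring stereocentre takes part.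

**Compound list**

1 | (S)-4-benzyloxazolidin-2-one | O=C1N[C@@H](Cc2ccccc2)CO1 | starting material
2 | methyl 4-chloro-4-oxobutanoate | COC(=O)CCC(=O)Cl | starting material
3 | methyl (S)-4-(4-benzyl-2-oxooxazolidin-3-yl)-4-oxobutanoate | COC(=O)CCC(=O)N1[C@@H](Cc2ccccc2)COC1=O | intermediate
4 | 1,3,5-trioxane | C1OCOCO1 | starting material
5 | methyl (R)-4-[(S)-4-benzyl-2-oxooxazolidin-3-yl]-3-(hydroxymethyl)-4-oxobutanoate | COC(=O)C[C@H](CO)C(=O)N1[C@@H](Cc2ccccc2)COC1=O | intermediate
6 | (S)-4-benzyl-3-[(R)-5-oxotetrahydrofuran-3-carbonyl]oxazolidin-2-one | O=C1C[C@H](CO1)C(=O)N1[C@@H](Cc2ccccc2)COC1=O | intermediate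
7 | (R)-5-oxotetrahydrofuran-3-carboxylic acid ((R)-paraconic acid) | O=C(O)[C@H]1COC(=O)C1 | intermediate
8 | syringaldehyde (4-hydroxy-3,5-dimethoxybenzaldehyde) | COc1cc(C=O)cc(OC)c1O | starting material
9 | 4-benzyloxy-3,5-dimethoxybenzaldehyde | COc1cc(C=O)cc(OC)c1OCc1ccccc1 | intermediate
10 | (4-benzyloxy-3,5-dimethoxyphenyl)methanol | COc1cc(CO)cc(OC)c1OCc1ccccc1 | intermediate
11 | 2-benzyloxy-5-(bromomethyl)-1,3-dimethoxybenzene | COc1cc(CBr)cc(OC)c1OCc1ccccc1 | intermediate
12 | (3R,4R)-4-(4-benzyloxy-3,5-dimethoxybenzyl)-5-oxotetrahydrofuran-3-carboxylic acid | O=C(O)[C@H]1COC(=O)[C@@H]1Cc1cc(OC)c(OCc2ccccc2)c(OC)c1 | intermediate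
13 | (3R,4R)-4-(4-benzyloxy-3,5-dimethoxybenzyl)-N-methoxy-N-methyl-5-oxotetrahydrofuran-3-carboxamide | CON(C)C(=O)[C@H]1COC(=O)[C@@H]1Cc1cc(OC)c(OCc2ccccc2)c(OC)c1 | intermediate
14 | ethynylmagnesium bromide | C#C[Mg]Br | starting material
15 | (3R,4R)-3-(4-benzyloxy-3,5-dimethoxybenzyl)-4-propioloyldihydrofuran-2(3H)-one | C#CC(=O)[C@H]1COC(=O)[C@@H]1Cc1cc(OC)c(OCc2ccccc2)c(OC)c1 | intermediate
16 | 2,3-dimethoxybuta-1,3-diene | C=C(OC)C(OC)=C | starting material
17 | (3R,4R)-3-(4-benzyloxy-3,5-dimethoxybenzyl)-4-(4,5-dimethoxycyclohexa-1,4-diene-1-carbonyl)dihydrofuran-2(3H)-one | COC1=C(OC)CC(=CC1)C(=O)[C@H]1COC(=O)[C@@H]1Cc1cc(OC)c(OCc2ccccc2)c(OC)c1 | intermediate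
18 | (3R,4R)-3-(4-benzyloxy-3,5-dimethoxybenzyl)-4-(3,4-dimethoxybenzoyl)dihydrofuran-2(3H)-one | COc1ccc(C(=O)[C@H]2COC(=O)[C@@H]2Cc2cc(OC)c(OCc3ccccc3)c(OC)c2)cc1OC | intermediate
19 | (3R,4R)-4-(3,4-dimethoxybenzyl)-3-(4-hydroxy-3,5-dimethoxybenzyl)dihydrofuran-2(3H)-one | COc1ccc(C[C@H]2COC(=O)[C@@H]2Cc2cc(OC)c(O)c(OC)c2)cc1OC | target

**Step count**

Total: 11 steps (steps 2 and 10 are each telescoped and counted once). Longest linear sequence: 8 steps (1, 2, 3, 7, 8, 9, 10, 11). The bromide 11 comes from a three-step side branch (4, 5, 6).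

**Steps most likely to fail, with fallbacks**

Step 10. The cycloaddition may be slower than thermal decay or polymerization of the terminal ynone, the enol-ether diene may hydrolyse or oligomerize, prolonged heating may epimerize C4, and the quinone may over-oxidize at the syringyl benzylic position. The fallback brings the veratryl ring in preformed and sets out from acid 12. Coupling with thiophenol (EDC·HCl, cat. DMAP, CH2Cl2, 0 °C) should give S-phenyl (3R,4R)-4-(4-benzyloxy-3,5-dimethoxybenzyl)-5-oxotetrahydrofuran-3-carbothioate F1. A base-free Liebeskind–Srogl coupling of this thioester with 3,4-dimethoxyphenylboronic acid (Pd2(dba)3, tri(2-furyl)phosphine, copper thiophene-2-carboxylate, THF, 50 °C) should then give ketone 18, where the route is rejoined before step 11.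

Step 9. The Grignard reagent may attack the lactone carbonyl in competition with the amide, the C–H next to the lactone carbonyl may be deprotonated, and during work-up the liberated amine may add to the triple bond or the ynone may undergo β-elimination. The fallback avoids organomagnesium chemistry and again sets out from acid 12. Oxalyl chloride with catalytic DMF (CH2Cl2, 0 °C → rt) should give (3R,4R)-4-(4-benzyloxy-3,5-dimethoxybenzyl)-5-oxotetrahydrofuran-3-carbonyl chloride F2. A Stille acyl coupling of this chloride with tributyl(ethynyl)stannane (PdCl2(PPh3)2 cat., PhMe, 60 °C) under neutral conditions should deliver ynone 15 directly, rejoining the route before step 10.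

Step 7. Dianion formation may be incomplete because the disodium salt is poorly soluble, the carboxylate may be O-alkylated, a second alkylation may occur, or the anti selectivity may be insufficient. The fallback alkylates a lactone whose C4 substituent is a protected alcohol and sets out from acid 7.
- Chemoselective reduction of the acid (BH3·SMe2, THF, 0 °C) should give (S)-4-(hydroxymethyl)dihydrofuran-2(3H)-one F3.
- Silylation (TBSCl, imidazole, DMF) should give (R)-4-{[tert-butyl(dimethyl)silyl]oxymethyl}dihydrofuran-2(3H)-one F4.
- Enolate alkylation (LiN(i-Pr)2, THF, −78 °C; then 11), anti to the C4 substituent, should give (3R,4R)-3-(4-benzyloxy-3,5-dimethoxybenzyl)-4-{[tert-butyl(dimethyl)silyl]oxymethyl}dihydrofuran-2(3H)-one F5.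
- Acidic desilylation (HF·pyridine, THF) should give (3R,4S)-3-(4-benzyloxy-3,5-dimethoxybenzyl)-4-(hydroxymethyl)dihydrofuran-2(3H)-one F6.
- Oxidation of the primary alcohol (TEMPO cat., PhI(OAc)2, MeCN/H2O) should return acid 12, where the route is rejoined before step 8.

The free alcohols F3 and F6 are kept away from base, because acyl migration between the two CH2O arms on C4 would erode the configuration at that centre.

**Further compounds**

F1 | step 10 | S-phenyl (3R,4R)-4-(4-benzyloxy-3,5-dimethoxybenzyl)-5-oxotetrahydrofuran-3-carbothioate | O=C(Sc1ccccc1)[C@H]1COC(=O)[C@@H]1Cc1cc(OC)c(OCc2ccccc2)c(OC)c1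
F2 | step 9 | (3R,4R)-4-(4-benzyloxy-3,5-dimethoxybenzyl)-5-oxotetrahydrofuran-3-carbonyl chloride | ClC(=O)[C@H]1COC(=O)[C@@H]1Cc1cc(OC)c(OCc2ccccc2)c(OC)c1
F3 | step 7 | (S)-4-(hydroxymethyl)dihydrofuran-2(3H)-one | OC[C@H]1COC(=O)C1
F4 | step 7 | (R)-4-{[tert-butyl(dimethyl)silyl]oxymethyl}dihydrofuran-2(3H)-one | CC(C)(C)[Si](C)(C)OC[C@H]1COC(=O)C1
F5 | step 7 | (3R,4R)-3-(4-benzyloxy-3,5-dimethoxybenzyl)-4-{[tert-butyl(dimethyl)silyl]oxymethyl}dihydrofuran-2(3H)-one | CC(C)(C)[Si](C)(C)OC[C@H]1COC(=O)[C@@H]1Cc1cc(OC)c(OCc2ccccc2)c(OC)c1
F6 | step 7 | (3R,4S)-3-(4-benzyloxy-3,5-dimethoxybenzyl)-4-(hydroxymethyl)dihydrofuran-2(3H)-one | OC[C@H]1COC(=O)[C@@H]1Cc1cc(OC)c(OCc2ccccc2)c(OC)c1
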